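## Retrosynthetic overview

- The plan rests on the 1,3-relationship inside the dihydropyranone ring (ring B) between the aryl ketone carbon C4 and the oxygen-bearing stereocenter C2, joined through the C3 methylene. C4 is treated as a dithiane-masked acyl anion and C2–C3 as a terminal (S)-epoxide.
- Endgame: target ⇐ 5,8-quinone ⇐ 5,8-dimethoxy spiro-thioketal (oxidative unmasking of C4=O and both phenols, then quinone reduction). O1–C2 ⇐ phenol plus (S)-carbinol by Mitsunobu inversion.
- Key bond: C3–C4 ⇐ lithiated 2-aryl-1,3-dithiane plus (S)-2-alkyloxirane. The aryl dithiane comes from 2,5-dimethoxyphenol by ortho-formylation; the oxirane comes from (S)-epichlorohydrin and a C16 Z-alkenyl Grignard reagent.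
- Ring order: aromatic ring A is bought. Ring B is the only ring of the target that is built, closed at O1–C2 after the C3–C4 bond exists. The dithiane and oxirane rings are temporary.

Key step: step 7

Assumption: (11Z)-hexadec-11-en-1-ol, a commercial pheromone alcohol, is used as bought with its Z double bond in place; atom labels O1, C2, C3, C4, C4a, C8a follow chroman-4-one numbering of the target.

## Route

Step 1
Reactants: 1 2,5-dimethoxyphenol
Product: 2 2-hydroxy-3,6-dimethoxybenzaldehyde
Conditions: MgCl2, Et3N, (CH2O)n, MeCN, reflux; aq HCl work-up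
Reagents that add atoms: paraformaldehyde (as formaldehyde), C=O
Why: Magnesium-mediated ortho-formylation (Casnati–Skattebøl reaction): the magnesium phenoxide of 1 delivers formaldehyde to the only free ortho carbon and a second formaldehyde oxidises the benzylic alkoxide by hydride transfer, so the aldehyde should appear flanked by OH and OMe.

Step 2
Reactants: 2 2-hydroxy-3,6-dimethoxybenzaldehyde
Product: 3 2-(1,3-dithian-2-yl)-3,6-dimethoxyphenol
Conditions: HS(CH2)3SH, BF3·OEt2, CH2Cl2, 0 °C → rt
Reagents that add atoms: propane-1,3-dithiol, SCCCS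
Why: Lewis-acid dithioacetalisation of an aromatic aldehyde, done before the acid-labile MOM group is introduced; the free phenol and the aryl methyl ethers are inert to BF3·OEt2 at this temperature.

Step 3
Reactants: 3 2-(1,3-dithian-2-yl)-3,6-dimethoxyphenol
Product: 4 2-[3,6-dimethoxy-2-(methoxymethoxy)phenyl]-1,3-dithiane
Conditions: NaH, DMF, 0 °C; then MOMCl, 0 °C → rt
Reagents that add atoms: chloromethyl methyl ether, COCCl
Why: Williamson O-alkylation of the sodium phenoxide with a reactive α-chloro ether; NaH does not touch the dithiane C–H, the phenoxide outcompetes thioether sulfur, and the MOM ether later serves as a lithium-coordinating ortho group.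

Step 4
Reactants: 5 (11Z)-hexadec-11-en-1-ol
Product: 6 (5Z)-16-bromohexadec-5-ene
Conditions: CBr4, PPh3, CH2Cl2, 0 °C
Reagents that add atoms: carbon tetrabromide, BrC(Br)(Br)Br
Why: Appel bromination of a primary alcohol under neutral conditions that should leave the Z double bond in place.

Step 5
Reactants: 6 (5Z)-16-bromohexadec-5-ene; 7 (S)-epichlorohydrin [(2S)-2-(chloromethyl)oxirane]
Product: 9 (2S,14Z)-1-chlorononadec-14-en-2-ol, via Grignard reagent 8 (not isolated)
Conditions: Mg (I2-activated), THF, 45 °C; then CuI (10 mol %), 7, THF, −40 → −10 °C; aq NH4Cl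
Reagents that add atoms: none
Why: Copper-catalysed Grignard opening of an epoxide: the organocopper species from 8 and CuI attacks the unsubstituted ring carbon of 7 in preference to the CH2Cl carbon, the C–O bond at the stereocenter is not touched, and the (S) centre of 7 is carried into 9 unchanged.

Step 6
Reactants: 9 (2S,14Z)-1-chlorononadec-14-en-2-ol
Product: 10 (2S)-2-[(12Z)-heptadec-12-en-1-yl]oxirane
Conditions: NaOH, MeOH/THF, 0 °C → rt
Reagents that add atoms: none
Why: Intramolecular Williamson (3-exo-tet) closure of the chlorohydrin alkoxide onto CH2Cl; the stereocenter is not the carbon undergoing displacement, so 10 should be (S).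

Step 7
Reactants: 4 2-[3,6-dimethoxy-2-(methoxymethoxy)phenyl]-1,3-dithiane; 10 (2S)-2-[(12Z)-heptadec-12-en-1-yl]oxirane
Product: 12 (2S,14Z)-1-{2-[3,6-dimethoxy-2-(methoxymethoxy)phenyl]-1,3-dithian-2-yl}nonadec-14-en-2-ol, via 2-lithio-1,3-dithiane 11 (not isolated)
Conditions: 4 (1.2 equiv), n-BuLi, THF, −30 °C; then 10, −30 °C → rt; aq NH4Cl
Reagents that add atoms: none
Why: n-BuLi removes the benzylic dithiane proton (acidified by two sulfur atoms and the aryl ring, and reached through coordination to the ortho OMOM and OMe oxygens) to give tertiary carbanion 11, which attacks the unsubstituted carbon of oxirane 10 in an SN2 opening driven by release of three-membered-ring strain, the lithium alkoxide being protonated on work-up. The closest known reaction type is the Corey–Seebach alkylation of 2-aryl-2-lithio-1,3-dithianes with terminal epoxides to give thioketal-masked β-hydroxy ketones. No ring is closed in this step; only the C3–C4 bond is formed. No new stereocenter is created: C2 keeps the (S) configuration of 10 because its C–O bond is not involved. The step needs regioselectivity for the terminal epoxide carbon, secured by the bulk of the tertiary carbanion, and chemoselective deprotonation at the dithiane carbon over the ring positions ortho to OMe, secured by the much higher acidity of the doubly sulfur-stabilised benzylic C–H at low temperature. Keeping C4 as a thioketal removes the dehydration and retro-aldol pathways of a free β-hydroxy ketone here and in the ring closure.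

Step 8
Reactants: 12 (2S,14Z)-1-{2-[3,6-dimethoxy-2-(methoxymethoxy)phenyl]-1,3-dithian-2-yl}nonadec-14-en-2-ol
Product: 13 2-{2-[(2S,14Z)-2-hydroxynonadec-14-en-1-yl]-1,3-dithian-2-yl}-3,6-dimethoxyphenol
Conditions: conc. HCl (cat.), MeOH/THF, 45 °C
Reagents that add atoms: none
Why: Acid-catalysed transacetalisation of the MOM ether to methanol; the thioketal, the aryl methyl ethers, the secondary alcohol and the alkene are stable to dilute methanolic HCl.

Step 9
Reactants: 13 2-{2-[(2S,14Z)-2-hydroxynonadec-14-en-1-yl]-1,3-dithian-2-yl}-3,6-dimethoxyphenol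
Product: 14 (2R)-2-[(12Z)-heptadec-12-en-1-yl]-5,8-dimethoxy-2,3-dihydrospiro[chromene-4,2'-[1,3]dithiane]
Conditions: PPh3, DIAD, THF, 0 °C → rt
Reagents that add atoms: none
Why: Intramolecular Mitsunobu etherification: the phenol displaces the alkoxyphosphonium ion of the secondary alcohol in a 6-exo-tet SN2 step, closing ring B at O1–C2 with inversion from (S) to (R), while the thioketal at C4 rules out β-elimination toward a conjugated ketone.

Step 10
Reactants: 14 (2R)-2-[(12Z)-heptadec-12-en-1-yl]-5,8-dimethoxy-2,3-dihydrospiro[chromene-4,2'-[1,3]dithiane]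
Product: 16 (2R)-2-[(12Z)-heptadec-12-en-1-yl]-2,3-dihydro-4H-chromene-4,5,8-trione, via dimethoxychromanone 15 (not isolated)
Conditions: (NH4)2Ce(NO3)6 (6 equiv), MeCN/H2O (4:1), 0 °C, short contact time; extraction, crude product used at once
Reagents that add atoms: water, O
Why: (NH4)2Ce(NO3)6 is an established reagent both for oxidative cleavage of 1,3-dithianes and for oxidative demethylation of para-dimethoxyarenes, so single-electron oxidation of the electron-rich aryl thioketal should release ketone 15, whose 5,8-dimethoxy ring is then oxidised to the para-quinone with loss of two methanol, the cold acidic medium sparing the isolated alkene and the C2 centre.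

Step 11
Reactants: 16 (2R)-2-[(12Z)-heptadec-12-en-1-yl]-2,3-dihydro-4H-chromene-4,5,8-trione
Product: 17 (2R)-2-[(12Z)-heptadec-12-en-1-yl]-5,8-dihydroxy-2,3-dihydro-4H-chromen-4-one
Conditions: Na2S2O4, EtOAc/H2O, rt, under Ar
Reagents that add atoms: none
Why: Two-electron reduction of a para-quinone to the hydroquinone by dithionite at near-neutral pH, which should leave the C4 ketone, the Z alkene and the base-sensitive C2 stereocenter (retro-oxa-Michael pathway) untouched.

## Compound list

1 | 2,5-dimethoxyphenol | COc1ccc(OC)c(O)c1 | starting material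
2 | 2-hydroxy-3,6-dimethoxybenzaldehyde | COc1ccc(OC)c(C=O)c1O | intermediate
3 | 2-(1,3-dithian-2-yl)-3,6-dimethoxyphenol | COc1ccc(OC)c(C2SCCCS2)c1O | intermediate
4 | 2-[3,6-dimethoxy-2-(methoxymethoxy)phenyl]-1,3-dithiane | COCOc1c(OC)ccc(OC)c1C1SCCCS1 | intermediate
5 | (11Z)-hexadec-11-en-1-ol | CCCC/C=C\CCCCCCCCCCO | starting material
6 | (5Z)-16-bromohexadec-5-ene | CCCC/C=C\CCCCCCCCCCBr | intermediate
7 | (S)-epichlorohydrin, (2S)-2-(chloromethyl)oxirane | ClC[C@@H]1CO1 | starting material
8 | [(11Z)-hexadec-11-en-1-yl]magnesium bromide (not isolated) | CCCC/C=C\CCCCCCCCCC[Mg]Br | intermediate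
9 | (2S,14Z)-1-chlorononadec-14-en-2-ol | CCCC/C=C\CCCCCCCCCCC[C@H](O)CCl | intermediate
10 | (2S)-2-[(12Z)-heptadec-12-en-1-yl]oxirane | CCCC/C=C\CCCCCCCCCCC[C@H]1CO1 | intermediate
11 | {2-[3,6-dimethoxy-2-(methoxymethoxy)phenyl]-1,3-dithian-2-yl}lithium (not isolated) | COCOc1c(OC)ccc(OC)c1C1([Li])SCCCS1 | intermediate
12 | (2S,14Z)-1-{2-[3,6-dimethoxy-2-(methoxymethoxy)phenyl]-1,3-dithian-2-yl}nonadec-14-en-2-ol | CCCC/C=C\CCCCCCCCCCC[C@H](O)CC1(SCCCS1)c1c(OC)ccc(OC)c1OCOC | intermediate
13 | 2-{2-[(2S,14Z)-2-hydroxynonadec-14-en-1-yl]-1,3-dithian-2-yl}-3,6-dimethoxyphenol | CCCC/C=C\CCCCCCCCCCC[C@H](O)CC1(SCCCS1)c1c(OC)ccc(OC)c1O | intermediate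
14 | (2R)-2-[(12Z)-heptadec-12-en-1-yl]-5,8-dimethoxy-2,3-dihydrospiro[chromene-4,2'-[1,3]dithiane] | CCCC/C=C\CCCCCCCCCCC[C@@H]1CC2(SCCCS2)c2c(OC)ccc(OC)c2O1 | intermediate
15 | (2R)-2-[(12Z)-heptadec-12-en-1-yl]-5,8-dimethoxy-2,3-dihydro-4H-chromen-4-one (not isolated) | CCCC/C=C\CCCCCCCCCCC[C@@H]1CC(=O)c2c(OC)ccc(OC)c2O1 | intermediate
16 | (2R)-2-[(12Z)-heptadec-12-en-1-yl]-2,3-dihydro-4H-chromene-4,5,8-trione | CCCC/C=C\CCCCCCCCCCC[C@@H]1CC(=O)C2=C(O1)C(=O)C=CC2=O | intermediate
17 | (2R)-2-[(12Z)-heptadec-12-en-1-yl]-5,8-dihydroxy-2,3-dihydro-4H-chromen-4-one | CCCC/C=C\CCCCCCCCCCC[C@@H]1CC(=O)c2c(O)ccc(O)c2O1 | target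

## Step count and risks

Total step count: 11 steps.
Longest linear sequence: 8 steps (steps 1, 2, 3, 7, 8, 9, 10, 11 from phenol 1; equally steps 4, 5, 6, 7, 8, 9, 10, 11 from alcohol 5).

Steps most likely to fail:

**Step 7 (key alkylation).** The carbanion carbon is tertiary and flanked by two ortho oxygen substituents, so its SN2 attack on the epoxide may be slower than proton return on warming or base-induced isomerisation of the epoxide, and the coupling may stall. The fallback opens the epoxide with the unhindered parent dithiane and attaches the aryl group afterwards by normal-polarity addition. It sets out from epoxide 10 and phenol 1 and comes back to the route at chromanone 15.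
- 2-Lithio-1,3-dithiane (1,3-dithiane, n-BuLi, THF, −20 °C) should open 10 at its terminal carbon to give (2S,14Z)-1-(1,3-dithian-2-yl)nonadec-14-en-2-ol F1.
- TBSCl/imidazole in DMF should give silyl ether F2, and MeI/CaCO3 in aqueous MeCN should unmask the aldehyde (3S,15Z)-3-{[tert-butyl(dimethyl)silyl]oxy}icos-15-enal F3.
- Separately, phenol 1 with NaH/MOMCl should give 1,4-dimethoxy-2-(methoxymethoxy)benzene F4, which n-BuLi (THF, 0 °C) should lithiate at the carbon lying between OMOM and OMe to give aryllithium F5.
- Addition of F5 to F3 at −78 °C should give carbinol F6 (both epimers at the new carbinol carbon, which is then oxidised), and Dess–Martin periodinane should give ketone F7.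
- Methanolic HCl should remove MOM and TBS to give hydroxy ketone F8, and PPh3/DIAD at 0 °C should close O1–C2 with inversion to give 15, isolated in this variant.
- 15 is then oxidised to 16 with the reagent of step 10.

**Step 10 (double oxidative unmasking).** The oxidation may be unselective: excess (NH4)2Ce(NO3)6 can attack sulfur residues or the alkene further, and the electron-poor acylquinone can be opened by water at C8a or lose configurational integrity at C2 on prolonged contact. The fallback separates the two unmaskings and removes the thioketal without an oxidant. It sets out from 14 and comes back at 16: MeI/CaCO3 in aqueous MeCN at 45 °C should hydrolyse the thioketal by S-alkylation to give 15 as an isolated compound, and a separate brief treatment of 15 with AgO (argentic oxide) and 6 M HNO3 in dioxane at rt should effect the oxidative demethylation to 16.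

**Step 9 (Mitsunobu closure).** The activated secondary alcohol may eliminate, or the hindered, electron-rich phenol may capture the alkoxyphosphonium ion too slowly, so that E2 loss competes with ring closure. The fallback separates activation from displacement and uses a sulfonate SN2 closure in place of the redox condensation. It sets out from 12 and comes back at 14: MsCl/Et3N in CH2Cl2 at 0 °C should give the (2S) mesylate F9 while the phenol is still MOM-protected, methanolic HCl at rt should remove MOM to give phenol mesylate F10, and K2CO3 in DMF at 40 °C should close ring B by intramolecular Williamson displacement with inversion.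

Further compounds
F1 | step 7 | (2S,14Z)-1-(1,3-dithian-2-yl)nonadec-14-en-2-ol | CCCC/C=C\CCCCCCCCCCC[C@H](O)CC1SCCCS1
F2 | step 7 | tert-butyl{[(2S,14Z)-1-(1,3-dithian-2-yl)nonadec-14-en-2-yl]oxy}dimethylsilane | CCCC/C=C\CCCCCCCCCCC[C@H](O[Si](C)(C)C(C)(C)C)CC1SCCCS1
F3 | step 7 | (3S,15Z)-3-{[tert-butyl(dimethyl)silyl]oxy}icos-15-enal | CCCC/C=C\CCCCCCCCCCC[C@H](O[Si](C)(C)C(C)(C)C)CC=O
F4 | step 7 | 1,4-dimethoxy-2-(methoxymethoxy)benzene | COCOc1cc(OC)ccc1OC
F5 | step 7 | [3,6-dimethoxy-2-(methoxymethoxy)phenyl]lithium | COCOc1c([Li])c(OC)ccc1OC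
F6 | step 7 | (3S,15Z)-3-{[tert-butyl(dimethyl)silyl]oxy}-1-[3,6-dimethoxy-2-(methoxymethoxy)phenyl]icos-15-en-1-ol (both C1 epimers) | CCCC/C=C\CCCCCCCCCCC[C@H](O[Si](C)(C)C(C)(C)C)CC(O)c1c(OC)ccc(OC)c1OCOC
F7 | step 7 | (3S,15Z)-3-{[tert-butyl(dimethyl)silyl]oxy}-1-[3,6-dimethoxy-2-(methoxymethoxy)phenyl]icos-15-en-1-one | CCCC/C=C\CCCCCCCCCCC[C@H](O[Si](C)(C)C(C)(C)C)CC(=O)c1c(OC)ccc(OC)c1OCOC
F8 | step 7 | (3S,15Z)-3-hydroxy-1-(2-hydroxy-3,6-dimethoxyphenyl)icos-15-en-1-one | CCCC/C=C\CCCCCCCCCCC[C@H](O)CC(=O)c1c(OC)ccc(OC)c1O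
F0 | step 10 | none | none
F9 | step 9 | (2S,14Z)-1-{2-[3,6-dimethoxy-2-(methoxymethoxy)phenyl]-1,3-dithian-2-yl}nonadec-14-en-2-yl methanesulfonate | CCCC/C=C\CCCCCCCCCCC[C@H](OS(C)(=O)=O)CC1(SCCCS1)c1c(OC)ccc(OC)c1OCOC
F10 | step 9 | (2S,14Z)-1-[2-(2-hydroxy-3,6-dimethoxyphenyl)-1,3-dithian-2-yl]nonadec-14-en-2-yl methanesulfonate | CCCC/C=C\CCCCCCCCCCC[C@H](OS(C)(=O)=O)CC1(SCCCS1)c1c(OC)ccc(OC)c1O
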